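Compare what the charge allows with what the readings show.

common to all: starting complex 0.050 M
- Sunday's: incoming ligand 0.035 M; temperature 25 °C; the very flask that is asked about, followed so far
- Tuesday's: incoming ligand 0.018 M; temperature 10 °C; run made earlier
- flask: incoming ligand 0.0350 M; temperature 25 °C; time 10 h

- Sunday's (time / h: complex with two exchanged / %): 1.50: 12.5; 3.00: 12.7; 5.00: 15.7; 6.00: 13.2; 8.00: 12.5; 10.0: 10.0
- Tuesday's (time / h: complex with two exchanged / %): 0.500: 1.8; 1.00: 1.5; 1.33: 0; 2.00: 1.8; 3.00: 2.0

(readings scatter by 1 percentage point)

- ash: at 10 h raise the temperature by 10 K, then wait 5.0 h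
- larch: change nothing and wait 5.0 h more
- cedar: at 10 h take out 90 % of the leaving ligand then present, then wait 5.0 h
- oak: at 10 h add incoming ligand, 100 % of the amount charged, then wait 5.0 h

- what is added takes up no volume worth counting

- complex with two exchanged, in percent of the starting complex first charged, at 10 h
- which option adds most complex with two exchanged ("none" when 2 percentage points or less is all one gets) (ash / larch / cedar / oak / none)
- complex with two exchanged present, in percent of the starting complex first charged, after ash
- complex with two exchanged present, in percent of the starting complex first charged, after oak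

1. Each complex with two exchanged takes two incoming ligands, and this flask charges fewer than two per starting complex. Incoming ligand is therefore the limiting reagent, and the ceiling is 35.0 % of the starting complex.

2. Sunday's run already reads 12.5 % at 1.50 h, and its last 3 readings average 11.9 %. That lies far below the ceiling, so I treat the plateau as a reversible balance.

3. The ceiling share, plateau fraction over ceiling, reads 34.0 %, about a third. Tuesday's run, colder and with less incoming ligand, reads 7.89 %. Two settings differ there, so I carry the share at 25 °C and hold it for more incoming ligand as my own assumption.

4. My reckoning puts this flask near 11.9 % at 10 h. Oak raises the ceiling to 70.0 %, twice the old one, while ash, larch and cedar leave it unchanged. Holding the share, I choose oak and expect 23.8 %; for ash I reckon no figure.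

5. The forecast says 11.5 %, oak, 9 % after ash and 33 % after oak, which is above my figure: “Extra ligand reopens formation”.

6. The flask gives 11.5 % at 10 h, a share of 32.9 %. The best option is oak, gaining 15 percentage points to reach 26.3 %; ash ends at 5.90 %.

    starting complex + incoming ligand ⇌ leaving ligand + complex with one exchanged (K = 3.50, k = 130 L mol⁻¹ h⁻¹, Ea = 53.0 kJ mol⁻¹, ΔH = −45.0 kJ mol⁻¹)
    complex with one exchanged + incoming ligand ⇌ leaving ligand + complex with two exchanged (K = 3.20, k = 44.0 L mol⁻¹ h⁻¹, Ea = 67.0 kJ mol⁻¹, ΔH = −64.0 kJ mol⁻¹)
    incoming ligand ⇌ dormant form (K = 9.90, k = 0.180 h⁻¹, Ea = 91.0 kJ mol⁻¹, ΔH = −14.0 kJ mol⁻¹)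
    (constants at 25 °C)

7. The neighbour flask with 0.060 M of incoming ligand has a ceiling of 60.0 %; the share read from Sunday's run predicts 20.4 %, and that flask holds 20.8 % at 10 h. This flask has not come to rest at 10 h: by 100 h complex with two exchanged falls to 6.54 %, a share of 18.7 %, while dormant form climbs from 19.7 % to 44.5 % of the incoming ligand charged.

(Readings and results are simulated with constants of no real substance; the scatter is artificial.)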